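Start with the tie.

common to all: substrate 0.071 M; second nucleophile 0.142 M
- elm: first nucleophile 0.035 M; run made earlier
- ash: first nucleophile 0.10 M; run made earlier
- beta: first nucleophile 0.130 M; time 5.0 min
- gamma: first nucleophile 0.0670 M; time 5.0 min

| run | time / min | other capture product / % | solvolysis product / % | over-reaction product / % | substrate / % | side product / % | target / % |
|---|---|---|---|---|---|---|---|
| elm | 1.00 | 9.3 | 11.9 | 3.5 | 62.3 | 1.5 | 10.1 |
| elm | 2.00 | 17.4 | 20.6 | 6.7 | 35.8 | 7.0 | 9.7 |
| elm | 3.00 | 24.4 | 24.4 | 13.3 | 22.2 | 8.9 | 8.9 |
| elm | 4.00 | 26.9 | 26.6 | 13.8 | 14.5 | 8.2 | 5.9 |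
| elm | 5.00 | 28.9 | 29.0 | 16.6 | 6.7 | 10.4 | 4.3 |
| ash | 0.417 | 2.5 | 3.5 | 0 | 80.2 | 0.9 | 10.7 |
| ash | 1.33 | 7.4 | 8.0 | 7.7 | 49.6 | 9.5 | 17.6 |
| ash | 2.50 | 11.2 | 10.9 | 16.3 | 27.0 | 14.6 | 16.9 |
| ash | 4.00 | 16.6 | 15.2 | 27.7 | 14.2 | 17.3 | 13.1 |
| ash | 5.00 | 16.3 | 14.2 | 32.8 | 8.2 | 15.3 | 8.5 |

(readings scatter by 1 percentage point)

- percentages count the substrate that a species holds: one side product counts as two
- what was read earlier has a scatter of 1 percentage point, one standard deviation

* which of these there is most of at the end, counted by the substrate in it, beta (side product / over-reaction product / other capture product / solvolysis product)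
* which of these there is most of at the end, counted by the substrate in it, gamma (side product / over-reaction product / other capture product / solvolysis product)
* amount of the one of these that there is most of at the end, in percent of the substrate charged, beta
* amount of the one of these that there is most of at the end, in percent of the substrate charged, gamma

At the last reading of elm, other capture product and solvolysis product stand at 28.9 % and 29.0 %, so we take 0.142 M of second nucleophile as the zero of the scale: an even split between those two.

Now turn the first nucleophile. What it captured sits in target, over-reaction product and half the side product, since a side product counts twice: 26.1 % in elm, 48.9 % in ash. The tied pair holds 57.9 % and 30.5 %. Divide the first amount by the second, then by the mean of charged and remaining first nucleophile: elm reads 17.5 L mol⁻¹, ash 19.4 L mol⁻¹. Their mean, 18.5 L mol⁻¹, is the capture ratio, a selectivity factor. The captured share is then ratio times concentration, over one plus that product.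

Second nucleophile, substrate and time stay as in those runs, so two readings carry over: the amount turned over, 81.7 %, and over-reaction product per unit share, 53.3 %.

In gamma the mean first nucleophile is about 0.0510 M, the share 48.5 %, and over-reaction product 25.9 %. Each tied product gets 21.1 %. In beta the mean is 0.110 M, the share 66.9 %, and over-reaction product 35.7 %. At the last reading of ash, side product stood at 15.3 %, below over-reaction product at 32.8 %.

The forecast gave 36 % for beta and 26 % for gamma, saying “Over-reaction product leads in both”.

The flasks give over-reaction product at 35.5 % in beta and over-reaction product at 26.6 % in gamma.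

    substrate + target → side product (k = 0.0870 L mol⁻¹ s⁻¹)
    intermediate → solvolysis product (k = 0.510 s⁻¹)
    first nucleophile + intermediate → target (k = 20.0 L mol⁻¹ s⁻¹)
    target → over-reaction product (k = 0.00750 s⁻¹)
    second nucleophile + intermediate → other capture product (k = 3.80 L mol⁻¹ s⁻¹)
    substrate → intermediate (k = 0.00780 s⁻¹)

From the end of gamma, with 55.3 % of its first nucleophile free, the same division gives 19.0 L mol⁻¹. The gap of 9 percentage points between the flasks comes from the difference in first nucleophile: with that difference taken away, so that beta holds gamma's charge of first nucleophile, beta stands at 26.6 % instead of 35.5 %.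

Take a neighbour of beta with 0.35 M of second nucleophile. The tie breaks, the ratio falls to 10.7 L mol⁻¹, the mean first nucleophile is 0.113 M, and over-reaction product comes to 29.2 %. That flask gives 29.4 %.

Readings and results come from a simulation with constants of no real substance.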